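**Retrosynthetic overview**

1. Target 19 comes from the bis-silyl flavanone 18 by fluoride desilylation. Rings A and B are bought as arenes (2,4,6-trihydroxybenzaldehyde, vanillin); ring C is the only ring made, and it is made last.
2. Ring C is closed by forming C3–C4: rhodium-catalysed enantioselective 6-endo hydroacylation of aldehyde 17, in which the formyl C–H on ring A adds across the enol ether O1–C2(ring B)=C3H2 and sets C2 as S.
3. Enabling feature: C4 is an aryl carbonyl on ring A, ortho to O1 and hydrogen-bonded by the 5-OH (so the formyl C–H faces O1). C2 carries only ring B, O1 and H, so C2=C3 is a 1,1-disubstituted, non-isomerisable alkene with a free terminus C3.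
4. The C8 prenyl group comes from a para-Claisen–Cope shift of the O5 prenyl ether (14 to 17). The enol ether comes from Petasis methylenation of aryl ester 11 with the aldehyde masked as an acetal. The ester comes from phenol 10 and acid 7.
5. Phenol 10 comes from 2,4,6-trihydroxybenzaldehyde (4-O-silylation, Mitsunobu prenylation). Acid 7 comes from vanillin (silylation, α-amino alkoxide-directed C2 lithiation and prenylation, Pinnick oxidation).

Key step: step 10

Remark: the sense of induction of the bisphosphine in step 10 cannot be assigned in advance; the DTBM-SEGPHOS enantiomer is to be chosen, after a first run, to deliver the 2S product (flavanone numbering is used for ring positions throughout).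

**Route**

Step 1
Reactants: 1 vanillin (4-hydroxy-3-methoxybenzaldehyde)
Product: 2 3-methoxy-4-(triisopropylsilyloxy)benzaldehyde
Conditions: TIPSCl, imidazole, DMF, rt
Reagents that add atoms: triisopropylsilyl chloride, CC(C)[Si](Cl)(C(C)C)C(C)C
Why: Phenol silylation of the only hydroxyl; the bulky triisopropylsilyl ether should survive the organolithium of step 2 and is a poor directing group, so C5 stays unactivated.

Step 2
Reactants: 2 3-methoxy-4-(triisopropylsilyloxy)benzaldehyde
Product: 6 3-methoxy-2-(3-methylbut-2-enyl)-4-(triisopropylsilyloxy)benzaldehyde, via lithium α-amino alkoxide 3 (not isolated), via C2-lithiated alkoxide 4 (not isolated), via prenylated alkoxide 5 (not isolated)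
Conditions: LiN(Me)CH2CH2NMe2 (from MeNHCH2CH2NMe2 and n-BuLi), THF, −20 °C; sec-BuLi, −78 → −30 °C; CuBr·SMe2 (10 mol %), prenyl bromide, −78 °C → rt; aq. NH4Cl
Reagents that add atoms: 1-bromo-3-methylbut-2-ene, CC(C)=CCBr
Why: Directed ortho-metalation: the lithium amide adds to the aldehyde to give an α-amino alkoxide that masks the carbonyl and, together with the 3-methoxy group, should direct sec-BuLi to the doubly activated C2, after which the aryllithium is alkylated at the primary carbon of prenyl bromide under copper catalysis and aqueous work-up returns the aldehyde.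

Step 3
Reactants: 6 3-methoxy-2-(3-methylbut-2-enyl)-4-(triisopropylsilyloxy)benzaldehyde
Product: 7 3-methoxy-2-(3-methylbut-2-enyl)-4-(triisopropylsilyloxy)benzoic acid
Conditions: NaClO2, NaH2PO4, 2-methyl-2-butene (20 equiv), t-BuOH–H2O, 0 °C → rt
Reagents that add atoms: sodium chlorite, [Na+].[O-]Cl=O
Why: Pinnick oxidation: chlorite oxidises the aldehyde selectively under buffered conditions, and the large excess of 2-methyl-2-butene should trap hypochlorous acid before it reaches the prenyl alkene.

Step 4
Reactants: 8 2,4,6-trihydroxybenzaldehyde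
Product: 9 4-(tert-butyldimethylsilyloxy)-2,6-dihydroxybenzaldehyde
Conditions: TBSCl (1.0 equiv), imidazole, DMF, −20 → 0 °C
Reagents that add atoms: tert-butyldimethylsilyl chloride, CC(C)(C)[Si](C)(C)Cl
Why: Regioselective phenol silylation: the 4-OH is the only hydroxyl not ortho to the formyl group, hence the most acidic and least hindered, while the two ortho hydroxyls are tied up by hydrogen bonding to the carbonyl.

Step 5
Reactants: 9 4-(tert-butyldimethylsilyloxy)-2,6-dihydroxybenzaldehyde
Product: 10 4-(tert-butyldimethylsilyloxy)-2-hydroxy-6-(3-methylbut-2-enyloxy)benzaldehyde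
Conditions: 3-methylbut-2-en-1-ol (1.05 equiv), PPh3, DIAD, THF, 0 °C → rt
Reagents that add atoms: 3-methylbut-2-en-1-ol, CC(C)=CCO
Why: Mitsunobu etherification: the two hydroxyls are equivalent and, once one is etherified, the other is locked in a hydrogen bond to the aldehyde, so the reaction should stop at the mono-ether, with SN2 attack at the primary carbon giving the unrearranged prenyl ether.

Step 6
Reactants: 10 4-(tert-butyldimethylsilyloxy)-2-hydroxy-6-(3-methylbut-2-enyloxy)benzaldehyde; 7 3-methoxy-2-(3-methylbut-2-enyl)-4-(triisopropylsilyloxy)benzoic acid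
Product: 11 5-(tert-butyldimethylsilyloxy)-2-formyl-3-(3-methylbut-2-enyloxy)phenyl 3-methoxy-2-(3-methylbut-2-enyl)-4-(triisopropylsilyloxy)benzoate
Conditions: DCC, DMAP (20 mol %), CH2Cl2, 0 °C → rt
Reagents that add atoms: none
Why: Steglich esterification: the acylpyridinium formed from the O-acylisourea should acylate the single free phenol under neutral conditions that leave both silyl ethers, the aldehyde and the prenyl groups untouched.

Step 7
Reactants: 11 5-(tert-butyldimethylsilyloxy)-2-formyl-3-(3-methylbut-2-enyloxy)phenyl 3-methoxy-2-(3-methylbut-2-enyl)-4-(triisopropylsilyloxy)benzoate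
Product: 12 5-(tert-butyldimethylsilyloxy)-2-(dimethoxymethyl)-3-(3-methylbut-2-enyloxy)phenyl 3-methoxy-2-(3-methylbut-2-enyl)-4-(triisopropylsilyloxy)benzoate
Conditions: HC(OMe)3 (10 equiv), PPTS (5 mol %), CH2Cl2, rt; Et3N
Reagents that add atoms: trimethyl orthoformate, COC(OC)OC
Why: Acetalisation: the electron-rich aryl aldehyde should form its dimethyl acetal under mild acid catalysis without methanolysis of the aryl ester, masking the carbonyl that would otherwise be methylenated in step 8.

Step 8
Reactants: 12 5-(tert-butyldimethylsilyloxy)-2-(dimethoxymethyl)-3-(3-methylbut-2-enyloxy)phenyl 3-methoxy-2-(3-methylbut-2-enyl)-4-(triisopropylsilyloxy)benzoate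
Product: 14 4-(tert-butyldimethylsilyloxy)-2-({1-[3-methoxy-2-(3-methylbut-2-enyl)-4-(triisopropylsilyloxy)phenyl]vinyl}oxy)-6-(3-methylbut-2-enyloxy)benzaldehyde, via enol ether acetal 13 (not isolated)
Conditions: Cp2TiMe2 (3 equiv), toluene, 70 °C, dark; filtration through basic alumina; then PPTS (10 mol %), acetone–H2O (20:1), 0 °C
Reagents that add atoms: dimethyltitanocene, [CH3-].[CH3-].[Ti+4].c1cc[cH-]c1.c1cc[cH-]c1; water, O
Why: Petasis methylenation: the non-acidic titanium methylidene converts the aryl benzoate into the aryl 1-arylvinyl ether while tolerating acetal, silyl ethers and alkenes, and the 2,4,6-trioxygenated benzaldehyde dimethyl acetal should then hydrolyse much faster than the aryl enol ether under buffered mild acid.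

Step 9
Reactants: 14 4-(tert-butyldimethylsilyloxy)-2-({1-[3-methoxy-2-(3-methylbut-2-enyl)-4-(triisopropylsilyloxy)phenyl]vinyl}oxy)-6-(3-methylbut-2-enyloxy)benzaldehyde
Product: 17 4-(tert-butyldimethylsilyloxy)-6-hydroxy-2-({1-[3-methoxy-2-(3-methylbut-2-enyl)-4-(triisopropylsilyloxy)phenyl]vinyl}oxy)-3-(3-methylbut-2-enyl)benzaldehyde, via ortho-dienone 15 (not isolated), via para-dienone 16 (not isolated)
Conditions: Eu(fod)3 (10 mol %), NaHCO3 (solid), ClCH2CH2Cl, 70 °C
Reagents that add atoms: none
Why: Aromatic Claisen rearrangement relayed by a Cope rearrangement (para-Claisen–Cope), the documented behaviour of ortho-acyl aryl prenyl ethers: trivalent europium chelated between the formyl and ether oxygens should speed the [3,3] shift to the only open ortho carbon, the ortho-dienone passes the inverted allyl unit by a second [3,3] shift to the para carbon (the future C8) as a normal prenyl group, and enolisation gives the hydrogen-bonded phenol; no stereocenter is formed.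

Step 10
Reactants: 17 4-(tert-butyldimethylsilyloxy)-6-hydroxy-2-({1-[3-methoxy-2-(3-methylbut-2-enyl)-4-(triisopropylsilyloxy)phenyl]vinyl}oxy)-3-(3-methylbut-2-enyl)benzaldehyde
Product: 18 (2S)-7-(tert-butyldimethylsilyloxy)-5-hydroxy-2-[3-methoxy-2-(3-methylbut-2-enyl)-4-(triisopropylsilyloxy)phenyl]-8-(3-methylbut-2-enyl)chroman-4-one
Conditions: [Rh(cod)Cl]2 (2.5 mol %), the appropriate enantiomer of DTBM-SEGPHOS (5.5 mol %), NaB[3,5-(CF3)2C6H3]4 (5 mol %), 1,4-dioxane, 60 → 90 °C
Reagents that add atoms: none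
Why: Proposed new method: cationic monovalent rhodium should insert into the formyl C–H bond of 17 to give an acyl rhodium hydride, the tethered enol ether then inserts into Rh–H with hydride going to C2 and rhodium to the terminal C3, and reductive elimination from the seven-membered acyl–alkyl rhodacycle forms the C3–C4 bond. The closest known reaction type is the rhodium–bisphosphine-catalysed endo- and enantioselective intramolecular hydroacylation of 1,1-disubstituted alkenes held ortho to an aromatic aldehyde (2-(1-arylvinyl)benzaldehydes to 3-arylindanones, ortho-(2-substituted allyl)benzaldehydes to 3-substituted tetralones); 17 is the oxygen analogue of the latter, an aryl enol ether, which has not been shown. Ring C closes in a 6-endo-trig mode (acyl carbon onto the alkene terminus); the 5-exo alternative should be disfavoured because it needs a fully substituted alkyl rhodium at C2 and would build a quaternary centre. The C2 stereocenter is created when hydride is delivered to one enantiotopic face of the enol ether and is controlled by the chiral bisphosphine alone (catalyst control). The step needs chemoselectivity against decarbonylation, against the prenyl alkenes and against alkene migration: the 5-OH···O=C hydrogen bond holds the formyl C–H toward O1 and the enol ether, the rigid aryl tether favours cyclisation over CO loss, the trisubstituted prenyl alkenes should not insert, and the enol ether has no allylic hydrogen and so cannot isomerise.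

Step 11
Reactants: 18 (2S)-7-(tert-butyldimethylsilyloxy)-5-hydroxy-2-[3-methoxy-2-(3-methylbut-2-enyl)-4-(triisopropylsilyloxy)phenyl]-8-(3-methylbut-2-enyl)chroman-4-one
Product: 19 (2S)-5,7-dihydroxy-2-[4-hydroxy-3-methoxy-2-(3-methylbut-2-enyl)phenyl]-8-(3-methylbut-2-enyl)chroman-4-one
Conditions: Bu4NF (2.5 equiv), AcOH (2.5 equiv), THF, 0 °C
Reagents that add atoms: none
Why: Fluoride desilylation of both aryl silyl ethers, buffered with acetic acid so that neither base-induced ring opening at C2 (loss of configuration) nor acid-induced cyclisation of the 7-OH onto the 8-prenyl group should occur.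

**Compound list**

1 | vanillin (4-hydroxy-3-methoxybenzaldehyde) | COc1cc(C=O)ccc1O | starting material
2 | 3-methoxy-4-(triisopropylsilyloxy)benzaldehyde | COc1cc(C=O)ccc1O[Si](C(C)C)(C(C)C)C(C)C | intermediate
3 | lithium α-amino alkoxide of 2 with N,N,N'-trimethylethylenediamine (not isolated) | COc1cc(C(O[Li])N(C)CCN(C)C)ccc1O[Si](C(C)C)(C(C)C)C(C)C | intermediate
4 | C2-lithiated alkoxide (not isolated) | COc1c([Li])c(C(O[Li])N(C)CCN(C)C)ccc1O[Si](C(C)C)(C(C)C)C(C)C | intermediate
5 | prenylated alkoxide (not isolated) | COc1c(CC=C(C)C)c(C(O[Li])N(C)CCN(C)C)ccc1O[Si](C(C)C)(C(C)C)C(C)C | intermediate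
6 | 3-methoxy-2-(3-methylbut-2-enyl)-4-(triisopropylsilyloxy)benzaldehyde | COc1c(CC=C(C)C)c(C=O)ccc1O[Si](C(C)C)(C(C)C)C(C)C | intermediate
7 | 3-methoxy-2-(3-methylbut-2-enyl)-4-(triisopropylsilyloxy)benzoic acid | COc1c(CC=C(C)C)c(C(=O)O)ccc1O[Si](C(C)C)(C(C)C)C(C)C | intermediate
8 | 2,4,6-trihydroxybenzaldehyde | O=Cc1c(O)cc(O)cc1O | starting material
9 | 4-(tert-butyldimethylsilyloxy)-2,6-dihydroxybenzaldehyde | O=Cc1c(O)cc(O[Si](C)(C)C(C)(C)C)cc1O | intermediate
10 | 4-(tert-butyldimethylsilyloxy)-2-hydroxy-6-(3-methylbut-2-enyloxy)benzaldehyde | O=Cc1c(O)cc(O[Si](C)(C)C(C)(C)C)cc1OCC=C(C)C | intermediate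
11 | 5-(tert-butyldimethylsilyloxy)-2-formyl-3-(3-methylbut-2-enyloxy)phenyl 3-methoxy-2-(3-methylbut-2-enyl)-4-(triisopropylsilyloxy)benzoate | COc1c(CC=C(C)C)c(C(=O)Oc2cc(O[Si](C)(C)C(C)(C)C)cc(OCC=C(C)C)c2C=O)ccc1O[Si](C(C)C)(C(C)C)C(C)C | intermediate
12 | dimethyl acetal of 11 | COc1c(CC=C(C)C)c(C(=O)Oc2cc(O[Si](C)(C)C(C)(C)C)cc(OCC=C(C)C)c2C(OC)OC)ccc1O[Si](C(C)C)(C(C)C)C(C)C | intermediate
13 | enol ether acetal, the dimethyl acetal of 14 (not isolated) | COc1c(CC=C(C)C)c(C(=C)Oc2cc(O[Si](C)(C)C(C)(C)C)cc(OCC=C(C)C)c2C(OC)OC)ccc1O[Si](C(C)C)(C(C)C)C(C)C | intermediate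
14 | 4-(tert-butyldimethylsilyloxy)-2-({1-[3-methoxy-2-(3-methylbut-2-enyl)-4-(triisopropylsilyloxy)phenyl]vinyl}oxy)-6-(3-methylbut-2-enyloxy)benzaldehyde | COc1c(CC=C(C)C)c(C(=C)Oc2cc(O[Si](C)(C)C(C)(C)C)cc(OCC=C(C)C)c2C=O)ccc1O[Si](C(C)C)(C(C)C)C(C)C | intermediate
15 | ortho-dienone, 5-(2-methylbut-3-en-2-yl)-6-oxocyclohexa-1,3-diene-1-carbaldehyde form of 14 (not isolated, configuration at the sp3 carbon undefined) | COc1c(CC=C(C)C)c(C(=C)OC2=C(C=O)C(=O)C(C(C)(C)C=C)C(O[Si](C)(C)C(C)(C)C)=C2)ccc1O[Si](C(C)C)(C(C)C)C(C)C | intermediate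
16 | para-dienone, 3-(3-methylbut-2-enyl)-6-oxocyclohexa-1,4-diene-1-carbaldehyde form (not isolated, configuration at the sp3 carbon undefined) | COc1c(CC=C(C)C)c(C(=C)OC2=C(C=O)C(=O)C=C(O[Si](C)(C)C(C)(C)C)C2CC=C(C)C)ccc1O[Si](C(C)C)(C(C)C)C(C)C | intermediate
17 | 4-(tert-butyldimethylsilyloxy)-6-hydroxy-2-({1-[3-methoxy-2-(3-methylbut-2-enyl)-4-(triisopropylsilyloxy)phenyl]vinyl}oxy)-3-(3-methylbut-2-enyl)benzaldehyde | COc1c(CC=C(C)C)c(C(=C)Oc2c(CC=C(C)C)c(O[Si](C)(C)C(C)(C)C)cc(O)c2C=O)ccc1O[Si](C(C)C)(C(C)C)C(C)C | intermediate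
18 | (2S)-7-(tert-butyldimethylsilyloxy)-5-hydroxy-2-[3-methoxy-2-(3-methylbut-2-enyl)-4-(triisopropylsilyloxy)phenyl]-8-(3-methylbut-2-enyl)chroman-4-one | COc1c(O[Si](C(C)C)(C(C)C)C(C)C)ccc([C@@H]2CC(=O)c3c(O)cc(O[Si](C)(C)C(C)(C)C)c(CC=C(C)C)c3O2)c1CC=C(C)C | intermediate
19 | (2S)-5,7-dihydroxy-2-[4-hydroxy-3-methoxy-2-(3-methylbut-2-enyl)phenyl]-8-(3-methylbut-2-enyl)chroman-4-one | COc1c(O)ccc([C@@H]2CC(=O)c3c(O)cc(O)c(CC=C(C)C)c3O2)c1CC=C(C)C | target

**Step count and risks**

Total steps: 11. Longest linear sequence: 9 steps (steps 1, 2, 3, 6, 7, 8, 9, 10, 11, from vanillin).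

The three steps most likely to fail:

1. Step 10 (proposed new method). The acyl group may be delivered to the internal alkene carbon (five-membered ring closure with a quaternary centre), the acyl rhodium hydride may lose CO before the alkene inserts, or facial discrimination in the hydride transfer may be poor. The fallback uses known chemistry, sets out from aldehyde 6 and returns to the route at 18. Commercial 2,4,6-trihydroxyacetophenone would be silylated and prenylated as in steps 4 and 5, giving 1-[4-(tert-butyldimethylsilyloxy)-2,6-dihydroxyphenyl]ethanone F1 and then 1-[4-(tert-butyldimethylsilyloxy)-2-hydroxy-6-(3-methylbut-2-enyloxy)phenyl]ethanone F2. Claisen–Schmidt condensation of F2 with 6 under aprotic conditions (LiN(SiMe3)2, THF, −78 °C → rt) should give the (E)-2'-hydroxychalcone F3. Its only free phenol closes ring C by oxa-Michael addition (NaOAc, EtOH, 60 °C) to the racemic 5-O-prenylflavanone F4. The europium-catalysed Claisen–Cope shift of step 9, here on the flavanone class for which it is documented, should give the racemic 8-prenyl-5-hydroxyflavanone F5 (racemic 18). Kinetic resolution by asymmetric transfer hydrogenation (RhCl(Cp*)(TsDPEN), HCO2H–Et3N, using the TsDPEN antipode that reduces the 2R ketone faster) should convert the unwanted enantiomer into the (2R,4R)-cis-flavan-4-ol F6 and leave (2S)-18.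

2. Step 8. Methylenation of the hindered aryl ester may stall, or the aryl enol ether may be cleaved by acid while the acetal is hydrolysed. The fallback sets out from 6 and 10 and returns at 14. Aldehyde 6 would be homologated with lithiated trimethylsilyldiazomethane (Colvin rearrangement; Me3SiCHN2, n-BuLi, THF, −78 °C → rt) to the arylacetylene 1-ethynyl-3-methoxy-2-(3-methylbut-2-enyl)-4-(triisopropylsilyloxy)benzene F8. Phenol 10 would then be added across the alkyne in the Markovnikov sense under gold catalysis (Au(IPr)NTf2, IPr = 1,3-bis(2,6-diisopropylphenyl)imidazol-2-ylidene, toluene, 60 °C). This forms the O–C2 bond by hydroalkoxylation, gives 14 directly, and needs neither the acetal nor an acid step.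

3. Step 9. The ortho-dienone may enolise before the Cope shift (leaving a 1,1-dimethylallyl group next to the new phenol), or the Lewis acid may trigger addition of the enol ether to the aldehyde or its cleavage. The fallback sets out from 14 and returns at 18 by inverting the order of the two steps. Aldehyde 14 would be cyclised under the conditions of step 10 to (2S)-7-(tert-butyldimethylsilyloxy)-2-[3-methoxy-2-(3-methylbut-2-enyl)-4-(triisopropylsilyloxy)phenyl]-5-(3-methylbut-2-enyloxy)chroman-4-one F7. The Eu(fod)3 Claisen–Cope shift would then be run on this flavanone, where chelation by the C4 ketone and O5 and the para shift to C8 are documented, to give 18.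

**Further compounds**

F1 | step 10 | 1-[4-(tert-butyldimethylsilyloxy)-2,6-dihydroxyphenyl]ethanone | CC(=O)c1c(O)cc(O[Si](C)(C)C(C)(C)C)cc1O
F2 | step 10 | 1-[4-(tert-butyldimethylsilyloxy)-2-hydroxy-6-(3-methylbut-2-enyloxy)phenyl]ethanone | CC(=O)c1c(O)cc(O[Si](C)(C)C(C)(C)C)cc1OCC=C(C)C
F3 | step 10 | (E)-1-[4-(tert-butyldimethylsilyloxy)-2-hydroxy-6-(3-methylbut-2-enyloxy)phenyl]-3-[3-methoxy-2-(3-methylbut-2-enyl)-4-(triisopropylsilyloxy)phenyl]prop-2-en-1-one | COc1c(CC=C(C)C)c(/C=C/C(=O)c2c(O)cc(O[Si](C)(C)C(C)(C)C)cc2OCC=C(C)C)ccc1O[Si](C(C)C)(C(C)C)C(C)C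
F4 | step 10 | racemic 7-(tert-butyldimethylsilyloxy)-2-[3-methoxy-2-(3-methylbut-2-enyl)-4-(triisopropylsilyloxy)phenyl]-5-(3-methylbut-2-enyloxy)chroman-4-one | COc1c(O[Si](C(C)C)(C(C)C)C(C)C)ccc(C2CC(=O)c3c(OCC=C(C)C)cc(O[Si](C)(C)C(C)(C)C)cc3O2)c1CC=C(C)C
F5 | step 10 | racemic 7-(tert-butyldimethylsilyloxy)-5-hydroxy-2-[3-methoxy-2-(3-methylbut-2-enyl)-4-(triisopropylsilyloxy)phenyl]-8-(3-methylbut-2-enyl)chroman-4-one | COc1c(O[Si](C(C)C)(C(C)C)C(C)C)ccc(C2CC(=O)c3c(O)cc(O[Si](C)(C)C(C)(C)C)c(CC=C(C)C)c3O2)c1CC=C(C)C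
F6 | step 10 | (2R,4R)-7-(tert-butyldimethylsilyloxy)-2-[3-methoxy-2-(3-methylbut-2-enyl)-4-(triisopropylsilyloxy)phenyl]-8-(3-methylbut-2-enyl)chromane-4,5-diol | COc1c(O[Si](C(C)C)(C(C)C)C(C)C)ccc([C@H]2C[C@@H](O)c3c(O)cc(O[Si](C)(C)C(C)(C)C)c(CC=C(C)C)c3O2)c1CC=C(C)C
F7 | step 9 | (2S)-7-(tert-butyldimethylsilyloxy)-2-[3-methoxy-2-(3-methylbut-2-enyl)-4-(triisopropylsilyloxy)phenyl]-5-(3-methylbut-2-enyloxy)chroman-4-one | COc1c(O[Si](C(C)C)(C(C)C)C(C)C)ccc([C@@H]2CC(=O)c3c(OCC=C(C)C)cc(O[Si](C)(C)C(C)(C)C)cc3O2)c1CC=C(C)C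
F8 | step 8 | 1-ethynyl-3-methoxy-2-(3-methylbut-2-enyl)-4-(triisopropylsilyloxy)benzene | COc1c(CC=C(C)C)c(C#C)ccc1O[Si](C(C)C)(C(C)C)C(C)C
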